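**Plan**

1. Retrosynthetic cuts: the C9 silyl ether, C3–H and C2–Br, then the C5 methylene (back to a ketone in a spiro vinylogous ester); then, together, the ring B bonds C6–C7 and C8–Cl; then C6–Cl and C6–C11, giving the dimedone isobutyl vinylogous ester and a five-carbon iodide from (R)-linalool.
2. Enabling feature: in ring B the CHCl carbon C8 lies one CH2 (C7) from the spiro carbon C6, and C6 is α to the ring A carbon C5 that carries the exocyclic methylene, a ketone in disguise. An α-keto radical at C6 and a vinyl group on C9 can therefore form C6–C7 and C8–Cl in one atom-transfer event.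
3. Forward order: ring A is bought as dimedone; the linalool chain, shortened by one carbon so that ring B is six-membered, is joined at C6 by enolate alkylation; C6 is chlorinated; copper-catalysed chlorine atom transfer closes ring B; ring A is then adjusted.
4. Stereochemistry: C9 comes from (R)-linalool; C6 and C8 are set in the key step under control of C9; C3 is set by hydride delivery trans to bromine.
5. C2 (C–Br) has no reliable substrate control: its epimers are carried and the (2S,3R) series is isolated after the reduction.

Key step: step 7

Remark (numbering): all spiro compounds use the spiro[5.5]undecane numbering of the target: C1 CMe2, C2 CHBr, C3 CHOH, C4 CH2, C5 C(=CH2), C6 spiro, C7 CH2, C8 CHCl, C9 C(Me)O, C10, C11; ring A is C1–C6, ring B is C6–C11.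
Remark (assumption): (R)-(−)-linalool is taken as commercially available in high enantiomeric purity.
Remark (isomers): 10, 11 and 13 are epimer mixtures at a centre that is lost later, and 16 and 17 are C2-epimer mixtures; one isomer is drawn in each case. The spiro descriptor changes from R (12–15) to S (16–19) only because the CIP priorities change when bromine enters at C2.

**Route**

Step 1
Reactants: 1 dimedone; 2 2-methylpropan-1-ol
Product: 3 3-isobutoxy-5,5-dimethylcyclohex-2-en-1-one
Conditions: 4-MeC6H4SO3H·H2O (cat.), toluene, reflux, Dean–Stark
Reagents that add atoms: none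
Why: Acid-catalysed O-alkylation of the enolised 1,3-dione (vinylogous Fischer esterification) is driven to the vinylogous ester by azeotropic removal of water, and no stereocentre is formed.

Step 2
Reactants: 4 (R)-linalool
Product: 5 (3R)-3,7-dimethyl-3-(triethylsilyloxy)octa-1,6-diene
Conditions: Et3SiOTf, 2,6-lutidine, CH2Cl2, −78 → 0 °C
Reagents that add atoms: triethylsilyl trifluoromethanesulfonate, CC[Si](CC)(CC)OS(=O)(=O)C(F)(F)F
Why: Silylation with a silyl triflate and a hindered pyridine base is the standard protection of a tertiary alcohol, and the carbinol stereocentre is not touched.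

Step 3
Reactants: 5 (3R)-3,7-dimethyl-3-(triethylsilyloxy)octa-1,6-diene
Product: 7 (4R)-4-methyl-4-(triethylsilyloxy)hex-5-enoic acid, via aldehyde 6 (not isolated)
Conditions: O3, pyridine, CH2Cl2, −78 °C (Sudan Red 7B end-point); then NaClO2, NaH2PO4, 2-methyl-2-butene, tBuOH–H2O, 0 °C → rt
Reagents that add atoms: ozone, [O-][O+]=O; sodium chlorite, [Na+].[O-]Cl=O
Why: Ozone attacks the electron-rich trisubstituted alkene much faster than the hindered vinyl group (chemoselective ozonolysis, with pyridine decomposing the carbonyl oxide to aldehyde 6), and the Pinnick oxidation with a hypochlorite scavenger then gives the acid without touching the vinyl group or the stereocentre.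

Step 4
Reactants: 7 (4R)-4-methyl-4-(triethylsilyloxy)hex-5-enoic acid
Product: 9 (3R)-5-iodo-3-methyl-3-(triethylsilyloxy)pent-1-ene, via Barton ester 8 (not isolated)
Conditions: DCC, N-hydroxypyridine-2-thione, 4-(dimethylamino)pyridine (cat.), CH2Cl2, 0 °C → rt, dark; then CHI3, benzene, hν (tungsten lamp), reflux
Reagents that add atoms: iodoform, IC(I)I
Why: In this Barton decarboxylative iodination the thiohydroxamate ester fragments under light to a primary pent-4-enyl radical that has no favourable cyclisation and abstracts iodine from iodoform, which removes the one carbon that would otherwise make ring B seven-membered and leaves the remote stereocentre untouched.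

Step 5
Reactants: 3 3-isobutoxy-5,5-dimethylcyclohex-2-en-1-one; 9 (3R)-5-iodo-3-methyl-3-(triethylsilyloxy)pent-1-ene
Product: 10 3-isobutoxy-5,5-dimethyl-6-[(3R)-3-methyl-3-(triethylsilyloxy)pent-4-en-1-yl]cyclohex-2-en-1-one (both C6 epimers)
Conditions: LiN(iPr)2, THF, −78 °C; then 9, DMPU, −78 °C → rt
Reagents that add atoms: none
Why: In this Stork–Danheiser alkylation LiN(iPr)2 removes the α′ proton of the vinylogous ester kinetically and the cross-conjugated enolate displaces the primary iodide; the new C6 centre forms as both epimers, which does not matter because C6 becomes planar in steps 6 and 7.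

Step 6
Reactants: 10 3-isobutoxy-5,5-dimethyl-6-[(3R)-3-methyl-3-(triethylsilyloxy)pent-4-en-1-yl]cyclohex-2-en-1-one
Product: 11 6-chloro-3-isobutoxy-5,5-dimethyl-6-[(3R)-3-methyl-3-(triethylsilyloxy)pent-4-en-1-yl]cyclohex-2-en-1-one (both C6 epimers)
Conditions: LiN(iPr)2, TMEDA, THF, −78 → 0 °C; then TsCl, −78 °C → rt
Reagents that add atoms: p-toluenesulfonyl chloride, Cc1ccc(cc1)S(Cl)(=O)=O
Why: The one remaining α′ hydrogen is removed to give the tetrasubstituted enolate, which is chlorinated at carbon by the sulfonyl chloride acting as a positive-chlorine donor (electrophilic enolate chlorination); both C–Cl epimers form and both converge in step 7.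

Step 7
Reactants: 11 6-chloro-3-isobutoxy-5,5-dimethyl-6-[(3R)-3-methyl-3-(triethylsilyloxy)pent-4-en-1-yl]cyclohex-2-en-1-one
Product: 12 (6R,8S,9R)-8-chloro-3-isobutoxy-1,1,9-trimethyl-9-(triethylsilyloxy)spiro[5.5]undec-3-en-5-one
Conditions: CuCl (20 mol %), tris(2-pyridylmethyl)amine (20 mol %), 2,2′-azobis(2-methylpropionitrile) (10 mol %), degassed 1,2-dichloroethane (0.02 M), 80 °C
Reagents that add atoms: none
Why: Monovalent copper bound to tris(2-pyridylmethyl)amine abstracts chlorine reversibly from either C6 epimer of 11 to give one planar tertiary α-keto radical, which adds to the terminal vinyl carbon; the resulting secondary C8 radical takes chlorine back from the divalent copper chloride complex, so C6–C7 and C8–Cl form in one catalytic atom-transfer event. The closest known reaction type is the copper-catalysed atom-transfer radical cyclisation (intramolecular Kharasch addition) of α-halo carbonyl compounds. Ring B closes in the 6-endo-trig mode. The spiro centre C6 is set by a chair-like transition state in which the CMe2 carbon of ring A is pseudo-equatorial on the forming ring and the C9 methyl is equatorial with the silyloxy group axial, so the linalool-derived C9 centre decides which face of the radical is attacked; C8 is set by equatorial chlorine delivery, because the axial face is shielded by the axial C5 carbonyl carbon, which places chlorine cis to the silyloxy group. The step needs 6-endo over 5-exo closure: the internal vinyl carbon sits next to the fully substituted C9 and would have to bond to a radical carbon that is itself flanked by CMe2, and high dilution, heat and a low standing concentration of divalent copper keep addition of this stabilised radical reversible, so that the cyclohexyl radical is the one that is trapped.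

Step 8
Reactants: 12 (6R,8S,9R)-8-chloro-3-isobutoxy-1,1,9-trimethyl-9-(triethylsilyloxy)spiro[5.5]undec-3-en-5-one
Product: 14 (6R,8S,9R)-8-chloro-1,1,9-trimethyl-9-(triethylsilyloxy)-5-[(trimethylsilyl)methyl]spiro[5.5]undec-4-en-3-one, via carbinol adduct 13 (not isolated)
Conditions: Me3SiCH2Li, CeCl3, THF, −78 → 0 °C; then 0.5 M aq. HCl, 0 °C
Reagents that add atoms: (trimethylsilyl)methyllithium, [Li]C[Si](C)(C)C
Why: The weakly basic organocerium reagent adds 1,2 to the hindered vinylogous ester carbonyl, and brief mild acid converts adduct 13 into the transposed enone with loss of isobutanol (Stork–Danheiser transposition) while the C–SiMe3 bond survives; the carbinol centre of 13 is lost again.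

Step 9
Reactants: 14 (6R,8S,9R)-8-chloro-1,1,9-trimethyl-9-(triethylsilyloxy)-5-[(trimethylsilyl)methyl]spiro[5.5]undec-4-en-3-one
Product: 16 (2S,6S,8S,9R)-2-bromo-8-chloro-1,1,9-trimethyl-9-(triethylsilyloxy)-5-[(trimethylsilyl)methyl]spiro[5.5]undec-4-en-3-one (2S drawn; 2R epimer also formed), via silyl dienol ether 15 (not isolated)
Conditions: LiN(iPr)2, THF, −78 °C, then Me3SiCl; then N-bromosuccinimide, NaHCO3, THF, −78 → 0 °C
Reagents that add atoms: N-bromosuccinimide, BrN1C(=O)CCC1=O
Why: As with isophorone, the amide base deprotonates the enone kinetically at the α′ carbon C2, and the bromo imide brominates the derived silyl dienol ether 15 at that carbon (α-bromination through a silyl enol ether); the remote ring B centres are not expected to bias the new C–Br centre, so both C2 epimers are carried forward and resolved at step 11.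

Step 10
Reactants: 16 (2S,6S,8S,9R)-2-bromo-8-chloro-1,1,9-trimethyl-9-(triethylsilyloxy)-5-[(trimethylsilyl)methyl]spiro[5.5]undec-4-en-3-one (C2-epimer mixture)
Product: 17 (2S,6S,8S,9R)-2-bromo-8-chloro-1,1,9-trimethyl-5-methylidene-9-(triethylsilyloxy)spiro[5.5]undecan-3-one (2S drawn; 2R epimer also present)
Conditions: Bu4NF, AcOH, THF, −40 → 0 °C; pH 7 buffer
Reagents that add atoms: none
Why: Fluoride cleaves the C–Si bond of the vinylogous α-silyl ketone to a dienolate that acetic acid protonates kinetically at the α carbon C4 (deconjugative protodesilylation), which leaves the double bond exocyclic at C5; buffering and low temperature are meant to prevent migration into conjugation and attack on the C–Br carbon.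

Step 11
Reactants: 17 (2S,6S,8S,9R)-2-bromo-8-chloro-1,1,9-trimethyl-5-methylidene-9-(triethylsilyloxy)spiro[5.5]undecan-3-one (C2-epimer mixture)
Product: 18 (2S,3R,6S,8S,9R)-2-bromo-8-chloro-1,1,9-trimethyl-5-methylidene-9-(triethylsilyloxy)spiro[5.5]undecan-3-ol
Conditions: iBu2AlH, THF, −78 °C; aq. potassium sodium tartrate; chromatography
Reagents that add atoms: none
Why: The aluminium hydride reduces the α-bromo ketone without touching the C–Br or C–Cl bonds, and because the axial methyl on C1 blocks axial attack (as in 3,3,5-trimethylcyclohexanone) hydride enters equatorially, so the new C3 hydroxyl is axial and cis to the equatorial bromine (substrate-controlled carbonyl reduction); the (2S,3R) isomer is separated here from the cis-bromohydrin that arises from the 2R epimer.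

Step 12
Reactants: 18 (2S,3R,6S,8S,9R)-2-bromo-8-chloro-1,1,9-trimethyl-5-methylidene-9-(triethylsilyloxy)spiro[5.5]undecan-3-ol
Product: 19 (2S,3R,6S,8S,9R)-2-bromo-8-chloro-1,1,9-trimethyl-5-methylidenespiro[5.5]undecane-3,9-diol (CNP0121782.1)
Conditions: HF·pyridine, pyridine, THF, 0 °C → rt
Reagents that add atoms: none
Why: Buffered hydrogen fluoride cleaves the tertiary Si–O bond (fluoride desilylation) under conditions that should neither ionise the tertiary carbinol nor disturb the two cis-halohydrins or the exocyclic alkene, and no stereocentre is touched.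

**Compound list**

1 | dimedone (5,5-dimethylcyclohexane-1,3-dione) | CC1(C)CC(=O)CC(=O)C1 | starting material
2 | 2-methylpropan-1-ol | CC(C)CO | starting material
3 | 3-isobutoxy-5,5-dimethylcyclohex-2-en-1-one | CC(C)COC1=CC(=O)CC(C)(C)C1 | intermediate
4 | (R)-linalool, (3R)-3,7-dimethylocta-1,6-dien-3-ol | CC(C)=CCC[C@@](C)(O)C=C | starting material
5 | (3R)-3,7-dimethyl-3-(triethylsilyloxy)octa-1,6-diene | CC(C)=CCC[C@@](C)(O[Si](CC)(CC)CC)C=C | intermediate
6 | (4R)-4-methyl-4-(triethylsilyloxy)hex-5-enal | O=CCC[C@@](C)(O[Si](CC)(CC)CC)C=C | intermediate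
7 | (4R)-4-methyl-4-(triethylsilyloxy)hex-5-enoic acid | OC(=O)CC[C@@](C)(O[Si](CC)(CC)CC)C=C | intermediate
8 | 2-thioxopyridin-1(2H)-yl (4R)-4-methyl-4-(triethylsilyloxy)hex-5-enoate (Barton ester) | S=C1C=CC=CN1OC(=O)CC[C@@](C)(O[Si](CC)(CC)CC)C=C | intermediate
9 | (3R)-5-iodo-3-methyl-3-(triethylsilyloxy)pent-1-ene | ICC[C@@](C)(O[Si](CC)(CC)CC)C=C | intermediate
10 | 3-isobutoxy-5,5-dimethyl-6-[(3R)-3-methyl-3-(triethylsilyloxy)pent-4-en-1-yl]cyclohex-2-en-1-one (both C6 epimers) | CC(C)COC1=CC(=O)C(CC[C@@](C)(O[Si](CC)(CC)CC)C=C)C(C)(C)C1 | intermediate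
11 | 6-chloro-3-isobutoxy-5,5-dimethyl-6-[(3R)-3-methyl-3-(triethylsilyloxy)pent-4-en-1-yl]cyclohex-2-en-1-one (both C6 epimers, one drawn) | CC(C)COC1=CC(=O)[C@@](Cl)(CC[C@@](C)(O[Si](CC)(CC)CC)C=C)C(C)(C)C1 | intermediate
12 | (6R,8S,9R)-8-chloro-3-isobutoxy-1,1,9-trimethyl-9-(triethylsilyloxy)spiro[5.5]undec-3-en-5-one | O=C1C=C(OCC(C)C)CC(C)(C)[C@]12CC[C@@](C)(O[Si](CC)(CC)CC)[C@@H](Cl)C2 | intermediate
13 | (6R,8S,9R)-8-chloro-3-isobutoxy-1,1,9-trimethyl-9-(triethylsilyloxy)-5-[(trimethylsilyl)methyl]spiro[5.5]undec-3-en-5-ol (C5 epimers) | C[Si](C)(C)CC1(O)C=C(OCC(C)C)CC(C)(C)[C@]12CC[C@@](C)(O[Si](CC)(CC)CC)[C@@H](Cl)C2 | intermediate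
14 | (6R,8S,9R)-8-chloro-1,1,9-trimethyl-9-(triethylsilyloxy)-5-[(trimethylsilyl)methyl]spiro[5.5]undec-4-en-3-one | C[Si](C)(C)CC1=CC(=O)CC(C)(C)[C@]12CC[C@@](C)(O[Si](CC)(CC)CC)[C@@H](Cl)C2 | intermediate
15 | (6R,8S,9R)-8-chloro-1,1,9-trimethyl-9-(triethylsilyloxy)-3-(trimethylsilyloxy)-5-[(trimethylsilyl)methyl]spiro[5.5]undeca-2,4-diene | C[Si](C)(C)CC1=CC(O[Si](C)(C)C)=CC(C)(C)[C@]12CC[C@@](C)(O[Si](CC)(CC)CC)[C@@H](Cl)C2 | intermediate
16 | (2S,6S,8S,9R)-2-bromo-8-chloro-1,1,9-trimethyl-9-(triethylsilyloxy)-5-[(trimethylsilyl)methyl]spiro[5.5]undec-4-en-3-one (carried with its 2R epimer) | C[Si](C)(C)CC1=CC(=O)[C@@H](Br)C(C)(C)[C@]12CC[C@@](C)(O[Si](CC)(CC)CC)[C@@H](Cl)C2 | intermediate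
17 | (2S,6S,8S,9R)-2-bromo-8-chloro-1,1,9-trimethyl-5-methylidene-9-(triethylsilyloxy)spiro[5.5]undecan-3-one (carried with its 2R epimer) | C=C1CC(=O)[C@@H](Br)C(C)(C)[C@]12CC[C@@](C)(O[Si](CC)(CC)CC)[C@@H](Cl)C2 | intermediate
18 | (2S,3R,6S,8S,9R)-2-bromo-8-chloro-1,1,9-trimethyl-5-methylidene-9-(triethylsilyloxy)spiro[5.5]undecan-3-ol | C=C1C[C@@H](O)[C@@H](Br)C(C)(C)[C@]12CC[C@@](C)(O[Si](CC)(CC)CC)[C@@H](Cl)C2 | intermediate
19 | (2S,3R,6S,8S,9R)-2-bromo-8-chloro-1,1,9-trimethyl-5-methylidenespiro[5.5]undecane-3,9-diol | C=C1C[C@@H](O)[C@@H](Br)C(C)(C)[C@]12CC[C@@](C)(O)[C@@H](Cl)C2 | target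

**Step count and risks**

Total step count: 12. Longest linear sequence: 11 steps (from 4 to 19, steps 2–12).

Steps most likely to fail:

Step 7. The tertiary radical may close 5-exo onto the internal vinyl carbon, or attack may occur on the wrong face of the radical, since the preference for methyl over silyloxy in the equatorial site is modest. The hindered tertiary chloride may also lose HCl before copper abstracts chlorine. The fallback changes how the radical is made and terminated; it sets out from ketone 10, before chlorination, and comes back at 12. Compound 10 would be heated with Mn(OAc)3·2H2O, LiCl and a little CuCl2 in acetic acid–acetonitrile (oxidative free-radical cyclisation). The enolate bound to trivalent manganese is oxidised to the same tertiary α-keto radical, so no carbon–chlorine precursor is needed. The radical can equilibrate between open and closed forms before the cyclohexyl radical is chlorinated by ligand transfer from divalent copper chloride. The stereochemical argument is the same as in step 7, and no compound outside the list is formed.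

Step 9. The remote ring B centres are unlikely to give facial discrimination at C2, and the two cis-bromohydrins of step 11 may be hard to separate. The fallback replaces substrate control and chromatography by reagent control; it sets out from 17 (C2-epimer mixture) and comes back at 18. The mixture would be reduced under Corey–Bakshi–Shibata conditions with (S)-1-methyl-3,3-diphenyltetrahydro-1H,3H-pyrrolo[1,2-c][1,3,2]oxazaborole and catecholborane in toluene at low temperature. The usual model, with the carbonyl bound anti to the larger C2 side, predicts hydride delivery to the face that gives the (3R) alcohol. For the (2S)-bromide this coincides with the substrate preference (matched), for the (2R)-bromide it opposes it (mismatched). Compound 18 should therefore form from the (2S) ketone, while the (2R) ketone remains, is removed easily as a ketone, is re-equilibrated at C2 (bromide exchange with Bu4NBr or brief acid-catalysed enolisation) and is resubmitted. No compound outside the list is formed.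

Step 10. Acetate or fluoride may move the exocyclic double bond into conjugation, or the dienolate may displace bromide (Favorskii-type ring contraction). The fallback uses allylsilane chemistry instead of dienolate chemistry; it sets out from 16 and comes back at 19. iBu2AlH at −78 °C would reduce the enone carbonyl of 16 to the allylic alcohol (2S,3R,6S,8S,9R)-2-bromo-8-chloro-1,1,9-trimethyl-9-(triethylsilyloxy)-5-[(trimethylsilyl)methyl]spiro[5.5]undec-4-en-3-ol F1, with the hydroxyl cis to bromine for the same reason as in step 11. HCl in methanol–CH2Cl2 would then protonate the allylsilane at C4 with loss of the trimethylsilyl group and shift of the double bond to the exocyclic position (protodesilylation with allylic transposition). The same acid removes the triethylsilyl group, so the sequence ends at 19 after separation from the diastereomer that stems from the 2R epimer. The bromine next to C3 should slow ionisation of the allylic alcohol, which is the competing 1,4-elimination.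

**Further compounds**

F0 | step 7 | none | none
F0 | step 9 | none | none
F1 | step 10 | (2S,3R,6S,8S,9R)-2-bromo-8-chloro-1,1,9-trimethyl-9-(triethylsilyloxy)-5-[(trimethylsilyl)methyl]spiro[5.5]undec-4-en-3-ol | C[Si](C)(C)CC1=C[C@@H](O)[C@@H](Br)C(C)(C)[C@]12CC[C@@](C)(O[Si](CC)(CC)CC)[C@@H](Cl)C2
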